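**Retrosynthetic overview**

1. Numbering follows the target SMILES after the acetyl group: C1 (OAc), C2–C8, O9, C10–C16, O17, C18. O17 bridges C16 and C18 across the ten-membered carbocycle C2–C3–C18–C10–C11–C12–C13–C14–C15–C16, and the adjacent quaternary C10 carries O9. This transannular ether next to a vicinal C–O is read as a C10–C18 epoxide opened by the C16 hydroxyl.
2. Disconnections, last to first: oxepane (O9–C8, Williamson closure from the C10 alkoxide), then tetrahydrofuran (O17–C18, transannular epoxide opening), then the cis epoxide of a (Z)-cyclodecene, then the ten-membered ring by intramolecular B-alkyl Suzuki coupling at C10–C11.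
3. C18=C10 comes from an α-iodo Wittig olefination of the C18 aldehyde, C11–C13 from allylation of a C14 Weinreb amide, and C1–O from Baeyer–Villiger oxidation of a cyclopentanone at C14.
4. The cyclohexane is made first, by an endo Diels–Alder reaction of a Roche-ester-derived (2Z,4E)-diene with (S)-4-silyloxycyclopentenone, which sets C1, C2, C3 and C6 against C16. Hydroxyl-directed hydrogenation then sets C4, and C7 comes from the Roche ester.
5. Ring order: cyclohexane, cyclodecene, tetrahydrofuran, oxepane.

Key step: step 21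

Remarks on the chemistry:
- An acetate at C1 would sit 1,3 to the C16 alkoxide and migrate under KH. C1–O and C8–O are therefore carried as benzyl ethers through the key step, and the acetate is put on afterwards.
- The C14 ketone is masked as a dioxolane, because a free β-alkoxide ketone would undergo retro-aldol cleavage under KH.
- Assumption: (S)-4-[(tert-butyldimethylsilyl)oxy]cyclopent-2-en-1-one is taken as a commercial chiral building block.

**Route**

Step 1
Reactants: 1 methyl (S)-3-hydroxy-2-methylpropanoate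
Product: 2 methyl (S)-3-(benzyloxy)-2-methylpropanoate
Conditions: BnOC(=NH)CCl3, TfOH (cat.), CH2Cl2/cyclohexane, rt
Reagents that add atoms: benzyl 2,2,2-trichloroacetimidate, N=C(OCc1ccccc1)C(Cl)(Cl)Cl
Why: Acid-catalysed imidate O-benzylation protects the primary alcohol without base, so the α-stereocentre (future C7) is not epimerised.

Step 2
Reactants: 2 methyl (S)-3-(benzyloxy)-2-methylpropanoate
Product: 3 (S)-3-(benzyloxy)-2-methylpropanal
Conditions: i-Bu2AlH, CH2Cl2, −78 °C
Reagents that add atoms: none
Why: Partial ester reduction stops at the aldehyde because the aluminium hemiacetal is stable at −78 °C.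

Step 3
Reactants: 3 (S)-3-(benzyloxy)-2-methylpropanal
Product: 4 (R)-{[(4,4-dibromo-2-methylbut-3-en-1-yl)oxy]methyl}benzene
Conditions: CBr4, PPh3, CH2Cl2, 0 °C
Reagents that add atoms: carbon tetrabromide, BrC(Br)(Br)Br
Why: Corey–Fuchs dibromo-olefination runs under near-neutral conditions, which keeps the α-stereocentre.

Step 4
Reactants: 4 (R)-{[(4,4-dibromo-2-methylbut-3-en-1-yl)oxy]methyl}benzene
Product: 6 methyl (R)-5-(benzyloxy)-4-methylpent-2-ynoate, via lithium acetylide 5 (not isolated)
Conditions: n-BuLi (2.1 equiv), THF, −78 → 0 °C; then ClCO2Me, −78 °C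
Reagents that add atoms: methyl chloroformate, COC(=O)Cl
Why: The second Corey–Fuchs stage (Br/Li exchange, 1,2-shift, deprotonation) gives the lithium acetylide, which is acylated in the same flask by the chloroformate.

Step 5
Reactants: 6 methyl (R)-5-(benzyloxy)-4-methylpent-2-ynoate
Product: 7 methyl (2Z,4E)-3-[(R)-1-(benzyloxy)propan-2-yl]hexa-2,4-dienoate
Conditions: (E)-MeCH=CHBr, t-BuLi, Et2O, −78 °C; CuI, THF, −40 °C; 6, −78 °C; NH4Cl/MeOH, −78 °C
Reagents that add atoms: (E)-1-bromoprop-1-ene, C/C=C/Br
Why: syn-Carbocupration of the ynoate by [(E)-MeCH=CH]2CuLi places the propenyl group on C4 cis to the α-hydrogen, and protonation at −78 °C keeps that geometry, so the ester ends cis to the C7 branch (2Z) with the propenyl unit still E.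

Step 6
Reactants: 7 methyl (2Z,4E)-3-[(R)-1-(benzyloxy)propan-2-yl]hexa-2,4-dienoate
Product: 8 (2Z,4E)-3-[(R)-1-(benzyloxy)propan-2-yl]hexa-2,4-dien-1-ol
Conditions: i-Bu2AlH (2.2 equiv), CH2Cl2, −78 °C
Reagents that add atoms: none
Why: 1,2-Reduction of the conjugated ester gives the dienol (C18–OH) without touching the diene geometry.

Step 7
Reactants: 8 (2Z,4E)-3-[(R)-1-(benzyloxy)propan-2-yl]hexa-2,4-dien-1-ol
Product: 9 triethylsilyl ether of dienol 8
Conditions: TESCl, imidazole, CH2Cl2, 0 °C
Reagents that add atoms: chlorotriethylsilane, CC[Si](Cl)(CC)CC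
Why: Silylation masks the hydroxyl, which would otherwise bind the Lewis acid of the next step, and the TES group can later be removed beside a secondary TBS ether.

Step 8
Reactants: 9 triethylsilyl ether of dienol 8; 10 (S)-4-[(tert-butyldimethylsilyl)oxy]cyclopent-2-en-1-one
Product: 11 cis-fused hexahydroindenone Diels–Alder adduct
Conditions: EtAlCl2 (0.3 equiv), CH2Cl2/toluene, −40 → 0 °C
Reagents that add atoms: none
Why: In this Lewis-acid-catalysed endo Diels–Alder reaction the more nucleophilic diene terminus C3 (adjacent to the branched C4 and remote from the C6 methyl) bonds to the enone β-carbon C2, the diene adds anti to the 16-silyloxy group, and the endo transition state places the C6 methyl and the C3 CH2OTES arm cis to the ring-fusion bonds C1–C14 and C2–C16, which sets C1, C2, C3 and C6 against C16.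

Step 9
Reactants: 11 cis-fused hexahydroindenone Diels–Alder adduct
Product: 12 C18 alcohol of the adduct
Conditions: PPTS (cat.), MeOH, 0 °C
Reagents that add atoms: none
Why: Mild acid methanolysis cleaves the primary TES ether and leaves the secondary TBS ether and the β-silyloxy ketone intact.

Step 10
Reactants: 12 C18 alcohol of the adduct
Product: 13 saturated cis-hydrindanone with C4 set
Conditions: H2 (1 atm), [Ir(cod)(PCy3)(py)]PF6 (5 mol%), CH2Cl2, rt
Reagents that add atoms: none
Why: In this hydroxyl-directed hydrogenation the C18 hydroxyl binds the cationic iridium centre and delivers H2 to the C4=C5 face syn to the CH2OH arm, so H-4 ends cis to C18 and the C7 branch trans to it.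

Step 11
Reactants: 13 saturated cis-hydrindanone with C4 set
Product: 14 cis-fused δ-lactone (O between C14 and C1)
Conditions: mCPBA, NaHCO3, CH2Cl2, rt
Reagents that add atoms: 3-chloroperoxybenzoic acid, OOC(=O)c1cccc(Cl)c1
Why: In the Baeyer–Villiger oxidation the more substituted C1 migrates with retention, which installs the C1–O bond in its final configuration and turns C14 into an acyl carbon.

Step 12
Reactants: 14 cis-fused δ-lactone
Product: 15 C18 aldehyde lactone
Conditions: DMP, NaHCO3, CH2Cl2, rt
Reagents that add atoms: none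
Why: Dess–Martin oxidation of the primary alcohol under buffered, non-basic conditions avoids epimerisation at C3.

Step 13
Reactants: 15 C18 aldehyde lactone
Product: 16 (Z)-vinyl iodide lactone
Conditions: EtPPh3I, n-BuLi, THF, 0 °C; I2, −78 °C; NaHMDS, −20 °C; 15, −78 °C
Reagents that add atoms: ethyltriphenylphosphonium iodide, CC[P+](c1ccccc1)(c1ccccc1)c1ccccc1.[I-]; iodine, [I][I]
Why: Wittig olefination with the α-iodo ylide Ph3P=C(I)CH3 (Stork–Zhao type) gives the (Z)-2-iodoalkene with iodine cis to C3 under kinetic control, and at −78 °C the ylide leaves the lactone and C3 untouched.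

Step 14
Reactants: 16 (Z)-vinyl iodide lactone
Product: 17 hydroxy Weinreb amide
Conditions: MeNH(OMe)·HCl, AlMe3, CH2Cl2, 0 °C → rt
Reagents that add atoms: N,O-dimethylhydroxylamine hydrochloride, CNOC.Cl
Why: Aluminium amide aminolysis opens the lactone to the C14 Weinreb amide and frees the C1 hydroxyl without enolising the β-silyloxy carbonyl.

Step 15
Reactants: 17 hydroxy Weinreb amide
Product: 18 C1 benzyl ether Weinreb amide
Conditions: BnOC(=NH)CCl3, TfOH (cat.), CH2Cl2, 0 °C
Reagents that add atoms: benzyl 2,2,2-trichloroacetimidate, N=C(OCc1ccccc1)C(Cl)(Cl)Cl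
Why: Acid-catalysed benzylation protects C1–OH without forming an alkoxide, which would re-close the lactone or eliminate the β-silyloxy group.

Step 16
Reactants: 18 C1 benzyl ether Weinreb amide
Product: 19 allyl ketone
Conditions: allylMgBr, THF, −78 °C
Reagents that add atoms: allylmagnesium bromide, C=CC[Mg]Br
Why: The chelated tetrahedral intermediate of the Weinreb ketone synthesis prevents over-addition, and a cold quench keeps the β,γ-unsaturated ketone from moving into conjugation.

Step 17
Reactants: 19 allyl ketone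
Product: 20 C14 dioxolane
Conditions: (TMSOCH2)2, TMSOTf (cat.), CH2Cl2, −78 → −20 °C
Reagents that add atoms: 1,2-bis(trimethylsilyloxy)ethane, C[Si](C)(C)OCCO[Si](C)(C)C
Why: Noyori ketalisation is aprotic and kinetic, so the ketone is masked without alkene migration or β-elimination of the silyloxy group.

Step 18
Reactants: 20 C14 dioxolane
Product: 22 (Z)-cyclodecene silyl ether, via alkylborane 21 (not isolated)
Conditions: 9-BBN, THF, rt; then Pd(dppf)Cl2 (10 mol%), AsPh3, Cs2CO3, DMF/THF/H2O, 50 °C, syringe-pump addition (final 2 mM)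
Reagents that add atoms: none
Why: Chemoselective hydroboration of the terminal alkene and intramolecular B-alkyl Suzuki–Miyaura coupling form C10–C11 with retention of the vinyl geometry, closing the ten-membered ring with the (Z)-C18=C10 alkene.

Step 19
Reactants: 22 (Z)-cyclodecene silyl ether
Product: 23 cis epoxide silyl ether
Conditions: mCPBA, NaHCO3, CH2Cl2, 0 °C
Reagents that add atoms: 3-chloroperoxybenzoic acid, OOC(=O)c1cccc(Cl)c1
Why: Prilezhaev epoxidation adds oxygen syn to the Z alkene (cis epoxide) and should attack the peripheral face, anti to the ring atom C2 across C3–C18, which is the face that leaves the rear of C18 open to the C16 oxygen.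

Step 20
Reactants: 23 cis epoxide silyl ether
Product: 24 epoxy alcohol (key-step precursor)
Conditions: TBAF, AcOH (1:1), THF, rt
Reagents that add atoms: none
Why: Fluoride desilylation buffered with acetic acid frees the C16 hydroxyl without base- or acid-induced opening of the epoxide.

Step 21
Reactants: 24 epoxy alcohol (key-step precursor)
Product: 25 oxa-bridged tertiary alcohol (key-step product)
Conditions: KH, THF, 0 °C → rt
Reagents that add atoms: none
Why: Deprotonation gives the C16 potassium alkoxide, which attacks C18 of the C10–C18 epoxide from the rear across the ten-membered ring in an intramolecular SN2 opening; the closest known reaction type is the transannular opening of a medium-ring epoxide by a hydroxyl group. The tetrahydrofuran ring (O17, C16, C2, C3, C18) closes in the 5-exo-tet mode, with the breaking C18–O bond outside the new ring. C18 is the only stereocentre that changes: it is inverted by the backside attack, so its configuration follows from the cis epoxide of step 19, while C10 keeps the epoxide oxygen with retention and C16 is untouched. The step needs attack at C18 and not at C10, and basic conditions secure this because the alkoxide prefers the secondary carbon over the fully substituted C10 and the five-membered transition state over the six-membered endo alternative. The medium ring holds O16 within reach of C18, the dioxolane blocks retro-aldol cleavage between C14 and C16, and the benzyl ethers at C1 and C8 leave no second nucleophile or migrating acyl group.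

Step 22
Reactants: 25 oxa-bridged tertiary alcohol
Product: 26 triol (C1–OH, C8–OH, C10–OH)
Conditions: H2 (1 atm), Pd(OH)2/C, EtOAc/EtOH, rt
Reagents that add atoms: none
Why: Hydrogenolysis removes both benzyl ethers, and no alkene remains while the ketal, ethers and tertiary alcohol are inert.

Step 23
Reactants: 26 triol
Product: 27 C8 mesylate
Conditions: MsCl (1.05 equiv), 2,4,6-collidine, CH2Cl2, −20 → 0 °C
Reagents that add atoms: methanesulfonyl chloride, CS(=O)(=O)Cl
Why: Sulfonylation is selective for the primary C8 hydroxyl over the hindered secondary C1 and tertiary C10 hydroxyls.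

Step 24
Reactants: 27 C8 mesylate
Product: 28 oxepane ketal alcohol
Conditions: NaH, THF, 0 → 45 °C
Reagents that add atoms: none
Why: Intramolecular Williamson etherification (7-exo-tet) by the C10 alkoxide closes the oxepane without touching a stereocentre, and the C1 alkoxide, trans to the C7 arm, cannot reach C8.

Step 25
Reactants: 28 oxepane ketal alcohol
Product: 29 C1 acetate ketal
Conditions: Ac2O, DMAP, pyridine, CH2Cl2, rt
Reagents that add atoms: acetic anhydride, CC(=O)OC(C)=O
Why: DMAP-catalysed acetylation of the only free hydroxyl installs the acetate while the ketone is still masked, so no hemiketal can interfere.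

Step 26
Reactants: 29 C1 acetate ketal
Product: 30 target CNP0288436.2
Conditions: PPTS, acetone/H2O, 50 °C
Reagents that add atoms: water, O
Why: Mild acid-catalysed ketal hydrolysis releases the C14 ketone under conditions that leave the acetate and the tertiary ether at C10 intact.

**Compound list**

1 | methyl (S)-3-hydroxy-2-methylpropanoate | COC(=O)[C@@H](C)CO | starting material
2 | methyl (S)-3-(benzyloxy)-2-methylpropanoate | COC(=O)[C@@H](C)COCc1ccccc1 | intermediate
3 | (S)-3-(benzyloxy)-2-methylpropanal | O=C[C@@H](C)COCc1ccccc1 | intermediate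
4 | (R)-{[(4,4-dibromo-2-methylbut-3-en-1-yl)oxy]methyl}benzene | BrC(Br)=C[C@@H](C)COCc1ccccc1 | intermediate
5 | lithium acetylide of (R)-4-(benzyloxy)-3-methylbut-1-yne (not isolated) | [Li]C#C[C@@H](C)COCc1ccccc1 | intermediate
6 | methyl (R)-5-(benzyloxy)-4-methylpent-2-ynoate | COC(=O)C#C[C@@H](C)COCc1ccccc1 | intermediate
7 | methyl (2Z,4E)-3-[(R)-1-(benzyloxy)propan-2-yl]hexa-2,4-dienoate | COC(=O)/C=C(\[C@@H](C)COCc1ccccc1)/C=C/C | intermediate
8 | (2Z,4E)-3-[(R)-1-(benzyloxy)propan-2-yl]hexa-2,4-dien-1-ol | OC/C=C(\[C@@H](C)COCc1ccccc1)/C=C/C | intermediate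
9 | triethylsilyl ether of dienol 8 | CC[Si](CC)(CC)OC/C=C(\[C@@H](C)COCc1ccccc1)/C=C/C | intermediate
10 | (S)-4-[(tert-butyldimethylsilyl)oxy]cyclopent-2-en-1-one | O=C1C[C@H](O[Si](C)(C)C(C)(C)C)C=C1 | starting material
11 | Diels–Alder adduct, cis-fused 2,3,3a,4,7,7a-hexahydroinden-1-one: C14 ketone, 16-OTBS anti to C3, C3–CH2OTES, C4=C5 with the (R)-CH(CH3)CH2OBn branch on C4, C6-methyl; H-1, H-2, H-3 and H-6 all cis | C[C@@H]1C=C([C@@H](C)COCc3ccccc3)[C@H](CO[Si](CC)(CC)CC)[C@@H]2[C@@H](O[Si](C)(C)C(C)(C)C)CC(=O)[C@H]12 | intermediate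
12 | C18 alcohol of 11 | C[C@@H]1C=C([C@@H](C)COCc3ccccc3)[C@H](CO)[C@@H]2[C@@H](O[Si](C)(C)C(C)(C)C)CC(=O)[C@H]12 | intermediate
13 | saturated cis-hydrindanone, H-4 cis to the C3–CH2OH arm | C[C@@H]1C[C@@H]([C@@H](C)COCc3ccccc3)[C@H](CO)[C@@H]2[C@@H](O[Si](C)(C)C(C)(C)C)CC(=O)[C@H]12 | intermediate
14 | cis-fused δ-lactone (O inserted between C14 and C1) | C[C@@H]1C[C@@H]([C@@H](C)COCc3ccccc3)[C@H](CO)[C@@H]2[C@@H](O[Si](C)(C)C(C)(C)C)CC(=O)O[C@H]12 | intermediate
15 | C18 aldehyde lactone | C[C@@H]1C[C@@H]([C@@H](C)COCc3ccccc3)[C@H](C=O)[C@@H]2[C@@H](O[Si](C)(C)C(C)(C)C)CC(=O)O[C@H]12 | intermediate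
16 | (Z)-vinyl iodide lactone, C3–CH=C(I)CH3 with iodine cis to C3 | C[C@@H]1C[C@@H]([C@@H](C)COCc3ccccc3)[C@H](/C=C(\I)C)[C@@H]2[C@@H](O[Si](C)(C)C(C)(C)C)CC(=O)O[C@H]12 | intermediate
17 | hydroxy Weinreb amide (C14 amide, free C1–OH) | C[C@@H]1C[C@@H]([C@@H](C)COCc3ccccc3)[C@H](/C=C(\I)C)[C@H]([C@@H](O[Si](C)(C)C(C)(C)C)CC(=O)N(C)OC)[C@@H]1O | intermediate
18 | C1 benzyl ether Weinreb amide | C[C@@H]1C[C@@H]([C@@H](C)COCc3ccccc3)[C@H](/C=C(\I)C)[C@H]([C@@H](O[Si](C)(C)C(C)(C)C)CC(=O)N(C)OC)[C@@H]1OCc4ccccc4 | intermediate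
19 | allyl ketone (C14 ketone carrying C13–C11) | C[C@@H]1C[C@@H]([C@@H](C)COCc3ccccc3)[C@H](/C=C(\I)C)[C@H]([C@@H](O[Si](C)(C)C(C)(C)C)CC(=O)CC=C)[C@@H]1OCc4ccccc4 | intermediate
20 | C14 dioxolane of 19 | C[C@@H]1C[C@@H]([C@@H](C)COCc3ccccc3)[C@H](/C=C(\I)C)[C@H]([C@@H](O[Si](C)(C)C(C)(C)C)CC5(CC=C)OCCO5)[C@@H]1OCc4ccccc4 | intermediate
21 | B-alkyl-9-BBN at C11 (not isolated) | C[C@@H]1C[C@@H]([C@@H](C)COCc3ccccc3)[C@H](/C=C(\I)C)[C@H]([C@@H](O[Si](C)(C)C(C)(C)C)CC5(CCCB6C7CCCC6CCC7)OCCO5)[C@@H]1OCc4ccccc4 | intermediate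
22 | (Z)-cyclodecene: ring C2–C3–C18=C10–C11–C12–C13–C14–C15–C16, 16-OTBS, C14 dioxolane, benzyl ethers at C1 and C8 | c4ccccc4CO[C@H]1[C@H]2[C@@H](O[Si](C)(C)C(C)(C)C)CC5(OCCO5)CCC/C(C)=C\[C@H]2[C@@H](C[C@H]1C)[C@@H](C)COCc6ccccc6 | intermediate
23 | cis C10–C18 epoxide silyl ether (oxygen anti to C2 across C3–C18) | c4ccccc4CO[C@H]1[C@H]2[C@@H](O[Si](C)(C)C(C)(C)C)CC5(OCCO5)CCC[C@]6(C)O[C@@H]6[C@H]2[C@@H](C[C@H]1C)[C@@H](C)COCc7ccccc7 | intermediate
24 | epoxy alcohol, key-step precursor (C16–OH, C10–C18 epoxide, C14 dioxolane) | c4ccccc4CO[C@H]1[C@H]2[C@@H](O)CC5(OCCO5)CCC[C@]6(C)O[C@@H]6[C@H]2[C@@H](C[C@H]1C)[C@@H](C)COCc7ccccc7 | intermediate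
25 | oxa-bridged tertiary alcohol, key-step product (tetrahydrofuran O17 between C16 and C18, C10–OH) | c4ccccc4CO[C@H]1[C@H]2[C@@H]3CC5(OCCO5)CCC[C@](C)(O)[C@@H](O3)[C@H]2[C@@H](C[C@H]1C)[C@@H](C)COCc6ccccc6 | intermediate
26 | triol (C1–OH, C8–OH, C10–OH) | O[C@H]1[C@H]2[C@@H]3CC5(OCCO5)CCC[C@](C)(O)[C@@H](O3)[C@H]2[C@@H](C[C@H]1C)[C@@H](C)CO | intermediate
27 | C8 mesylate | O[C@H]1[C@H]2[C@@H]3CC5(OCCO5)CCC[C@](C)(O)[C@@H](O3)[C@H]2[C@@H](C[C@H]1C)[C@@H](C)COS(C)(=O)=O | intermediate
28 | oxepane ketal alcohol (O9 between C8 and C10, free C1–OH) | O[C@H]1[C@@H]2[C@@H]3[C@@H](C[C@H]1C)[C@@H](C)CO[C@@]1(C)CCCC4(OCCO4)C[C@@H]2O[C@@H]31 | intermediate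
29 | C1 acetate ketal | CC(=O)O[C@H]1[C@@H]2[C@@H]3[C@@H](C[C@H]1C)[C@@H](C)CO[C@@]1(C)CCCC4(OCCO4)C[C@@H]2O[C@@H]31 | intermediate
30 | CNP0288436.2 | CC(=O)O[C@H]1[C@@H]2[C@@H]3[C@@H](C[C@H]1C)[C@@H](C)CO[C@@]1(C)CCCC(=O)C[C@@H]2O[C@@H]31 | target

**Step count**

Total steps: 26. Longest linear sequence: 26 steps, from 1 to 30 (10 enters at step 8).

**Steps most likely to fail, with fallbacks**

Step 18 (ring closure). A strained ten-membered ring must form, so intermolecular coupling to oligomers, protodeboronation or β-hydride elimination of the alkylpalladium intermediate may outrun the closure. The fallback closes the ring by olefin metathesis. It sets out from 18 and comes back at 22.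
- Stille coupling of 18 with allyltributylstannane (Pd(PPh3)4, CuI, DMF) should give the skipped-diene Weinreb amide F1.
- Vinylmagnesium bromide (THF, −78 → 0 °C, acidic quench) should give the vinyl ketone F2.
- Ring-closing metathesis with the second-generation Hoveyda–Grubbs catalyst RuCl2(=CH-2-(i-PrO)C6H4)(H2IMes) in toluene at 80 °C under high dilution should join C12 and C13 to give the cyclodecadienone F3. Its enone geometry is of no consequence and is drawn Z.
- Conjugate reduction with [(Ph3P)CuH]6 in wet toluene should give the saturated macrocyclic ketone F4.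
- Ketalisation as in step 17 then returns 22.

Step 8 (cycloaddition). The β-silyloxy enone may lose silanol under the Lewis acid, or the trisubstituted diene may add too slowly, so that regio- and endo-selectivity erode at the temperatures then needed. The fallback adds an activating ester to the dienophile. It sets out from 10 (with 9) and comes back at 11.
- Iodination of 10 (I2, pyridine, CH2Cl2) should give (S)-4-[(tert-butyldimethylsilyl)oxy]-2-iodocyclopent-2-en-1-one F5.
- Methoxycarbonylation (CO, MeOH, PdCl2(PPh3)2, Et3N) should give methyl (S)-3-[(tert-butyldimethylsilyl)oxy]-5-oxocyclopent-1-ene-1-carboxylate F6.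
- This doubly activated dienophile should combine with 9 at 0 °C with ZnCl2, ketone endo and anti to the silyloxy group, to give the angular ester adduct F7.
- Dealkoxycarbonylation (LiCl, wet DMSO, 120 °C), with protonation to the cis ring fusion, returns 11.

Step 19 (epoxidation). Attack of the peracid on the inner face of the ring alkene (poor or reversed facial selectivity) would place the epoxide oxygen syn to the C16 oxygen, and the rear of C18 would then be closed to it. The fallback delivers oxygen to the opposite face. It sets out from 22 and comes back at 23.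
- NBS in aqueous acetone at 0 °C should form the bromonium ion on the face that the peracid prefers, and water should open it at the tertiary C10 from the other side to give the anti bromohydrin F8.
- K2CO3 in MeOH closes the epoxide with inversion at C18, so the oxygen ends on the face opposite to that reached by direct epoxidation, which is 23.

**Further compounds**

F1 | step 18 | skipped-diene Weinreb amide, C3–CH=C(CH3)CH2CH=CH2 with Z geometry | C[C@@H]1C[C@@H]([C@@H](C)COCc3ccccc3)[C@H](/C=C(\CC=C)C)[C@H]([C@@H](O[Si](C)(C)C(C)(C)C)CC(=O)N(C)OC)[C@@H]1OCc4ccccc4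
F2 | step 18 | vinyl ketone at C14 | C[C@@H]1C[C@@H]([C@@H](C)COCc3ccccc3)[C@H](/C=C(\CC=C)C)[C@H]([C@@H](O[Si](C)(C)C(C)(C)C)CC(=O)C=C)[C@@H]1OCc4ccccc4
F3 | step 18 | cyclodecadienone with C12=C13 enone and (Z)-C18=C10 | c4ccccc4CO[C@H]1[C@H]2[C@@H](O[Si](C)(C)C(C)(C)C)CC(=O)/C=C\C/C(C)=C\[C@H]2[C@@H](C[C@H]1C)[C@@H](C)COCc6ccccc6
F4 | step 18 | (Z)-cyclodecenone with free C14 ketone | c4ccccc4CO[C@H]1[C@H]2[C@@H](O[Si](C)(C)C(C)(C)C)CC(=O)CCC/C(C)=C\[C@H]2[C@@H](C[C@H]1C)[C@@H](C)COCc6ccccc6
F5 | step 8 | (S)-4-[(tert-butyldimethylsilyl)oxy]-2-iodocyclopent-2-en-1-one | O=C1C[C@H](O[Si](C)(C)C(C)(C)C)C=C1I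
F6 | step 8 | methyl (S)-3-[(tert-butyldimethylsilyl)oxy]-5-oxocyclopent-1-ene-1-carboxylate | COC(=O)C1=C[C@@H](O[Si](C)(C)C(C)(C)C)CC1=O
F7 | step 8 | Diels–Alder adduct with angular methyl ester at C1 | C[C@@H]1C=C([C@@H](C)COCc3ccccc3)[C@H](CO[Si](CC)(CC)CC)[C@@H]2[C@@H](O[Si](C)(C)C(C)(C)C)CC(=O)[C@]12C(=O)OC
F8 | step 19 | anti bromohydrin (C18–Br, C10–OH) of cyclodecene 22 | c4ccccc4CO[C@H]1[C@H]2[C@@H](O[Si](C)(C)C(C)(C)C)CC5(OCCO5)CCC[C@](C)(O)[C@@H](Br)[C@H]2[C@@H](C[C@H]1C)[C@@H](C)COCc6ccccc6
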